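A small charge of substrate, 0.020 M, stands in this flask, reagent goes in as two equal portions, and two smaller runs show what to expect at 20 min.

| flask | substrate | reagent | remark | time |
|---|---|---|---|---|
| autumn | 0.010 M | 1 equiv (in portions, 2) | run made earlier; portions every 10 min |  |
| noon | 0.015 M | 1 equiv (in portions, 2) | run made earlier; portions every 10 min |  |
| flask | 0.020 M | 1.00 equiv (in portions, 2) | the portions of reagent follow each other after 10 min, the first at the start | 20 min |

- autumn (time / min: product / %, substrate / %): 2.50: 1.7, 98.5; 5.00: 1.5, 98.2; 8.00: 2.4, 96.6; 10.0: 3.3, 96.3; 12.0: 5.7, 94.7; 15.0: 7.2, 92.8
- noon (time / min: product / %, substrate / %): 1.33: 1.0, 99.4; 2.00: 3.1, 97.9; 4.00: 3.5, 96.3; 6.00: 4.5, 96.2; 10.0: 5.0, 94.1; 15.0: 12.1, 88.3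

(each reading ± 0.5 percentage points)



- concentration of product at 20 min, in M
- concentration of substrate at 20 min, in M
- concentration of reagent at 20 min, in M

In both runs substrate lost matches product found within the scatter, and substrate stays at 88.3% or above up to 15.0 min, so over those times it can be frozen at its charge. Between autumn's 7.2% and noon's 12.1%, both read at 15.0 min, the fraction converted reads as rising with the substrate charge to the power 1.28. This power, at fixed time and recipe, is the charge exponent, the apparent overall order less one.

The gain after the first portion also fades in the readings: pooled over both runs, 66.3% of the gain up to 10.0 min has arrived by 5.00 min. If the second portion fades alike, noon reckons to 15.7% at 20 min, and the exponent lifts that to 22.7% of the charge for this flask, leaving 77.3% of its substrate. Reagent was read in neither run. If each product takes one reagent, that same 77.3% of its own charge is this flask's reckoned ceiling for reagent, and the fading in noon, with substrate still at 94.1% at 10.0 min, suggests a lower figure. Add no solvent: autumn's thinner charge had converted less than noon's by 15.0 min, and the reckoning assumes the second portion at 10 min.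

The forecast gives 0.0042 M product, 0.0158 M substrate and 0.0158 M reagent, on its reading: “Substrate lost matches product formed”. The flask gives 0.00434 M product, 0.0157 M substrate and 0.00631 M reagent, so product stands at 21.7% of the charge against the reckoned 22.7%.

    substrate + reagent → product, rate k1*[substrate]*[reagent]^1.5 (k = 20.0 /M^1.5/min)
    reagent ⇌ dormant form (K = 1.50, k = 0.150 /min)

While substrate fell to 78.3% through the product step, its half-life by that step being 150 min at 8.54 min, reagent passed into the dormant form with a shorter half-life of 4.6 min, forward rate alone. At 20.0 min the dormant form holds 0.00935 M beside 0.00631 M reagent and 0.00434 M product, together 0.0200 M of the 0.020 M of reagent charged. Carried from this flask's 21.7% to the neighbour charged with 0.012 M, the exponent gives 11.3%, and that neighbour holds 12.0%.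

The readings are simulated on assumed constants, and the scatter is random.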